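**Retrosynthetic overview**
1. Target 11 comes from the tris-MOM chalcone 10 by global MOM removal.
2. The enone C=C of 10 is cut by a Claisen–Schmidt disconnection into the ring A methyl ketone 7 and the ring B aldehyde 8.
3. Key disconnection: the aryl–CH2 bond of 7 is cut into aryl iodide 3 and (R)-lavandulol 4, joined in a visible-light iridium/nickel deoxygenative coupling. The only stereocentre is bought in 4.
4. Iodide 3 comes from the commercial ketone 1 by 4-O-MOM protection and ortho-iodination.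
5. No ring is formed: ring A and ring B are both bought intact.

Assumption: (R)-(−)-lavandulol 4 (the natural, enantiopure terpene alcohol), benzoxazolium salt 5 and aldehyde 8 are taken as catalogue items; the target's (S) descriptor is the same spatial arrangement as (R)-4, because replacing O by aryl only changes the CIP ranking.

**Step 1**
Reactants: 1 1-(2,4-dihydroxy-6-methoxyphenyl)ethan-1-one
Product: 2 1-[2-hydroxy-6-methoxy-4-(methoxymethoxy)phenyl]ethan-1-one
Conditions: MOMCl (1.2 equiv), i-Pr2NEt (1.5 equiv), CH2Cl2, 0 °C → rt, 3 h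
Reagents that add atoms: chloromethyl methyl ether (MOMCl), COCCl
Why: Williamson-type O-alkylation (MOM protection) in which the 2-OH is locked in a hydrogen bond to the acetyl carbonyl, so only the free 4-OH reacts under amine-base conditions; no stereocentre is involved.

**Step 2**
Reactants: 2 1-[2-hydroxy-6-methoxy-4-(methoxymethoxy)phenyl]ethan-1-one
Product: 3 1-[2-hydroxy-3-iodo-6-methoxy-4-(methoxymethoxy)phenyl]ethan-1-one
Conditions: NIS (1.05 equiv), DMF, 0 °C → rt, 2 h, dark
Reagents that add atoms: N-iodosuccinimide (NIS), O=C1CCC(=O)N1I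
Why: Electrophilic aromatic iodination goes ortho to the chelated free phenol (C3, also para to OMe) rather than to C5, which is flanked by two ethers, as is established for 2-hydroxy-4,6-dialkoxyacetophenones; the neutral succinimide by-product leaves the MOM ether intact.

**Step 3**
Reactants: 3 1-[2-hydroxy-3-iodo-6-methoxy-4-(methoxymethoxy)phenyl]ethan-1-one; 4 (2R)-5-methyl-2-(prop-1-en-2-yl)hex-4-en-1-ol ((R)-lavandulol); 5 5,7-di-tert-butyl-3-phenyl-1,3-benzoxazol-3-ium tetrafluoroborate
Product: 7 1-{2-hydroxy-6-methoxy-4-(methoxymethoxy)-3-[(2S)-5-methyl-2-(prop-1-en-2-yl)hex-4-en-1-yl]phenyl}ethan-1-one, via lavandulyl benzoxazoline aminal 6 (not isolated)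
Conditions: 4 (1.6 equiv), 5 (1.5 equiv), pyridine (1.5 equiv), MTBE, rt, 15 min, filter; then 3 (1.0 equiv), [Ir(ppy)2(dtbbpy)]PF6 (1.5 mol%), NiBr2(dme) (10 mol%), dtbbpy (12 mol%), quinuclidine (1.8 equiv), MTBE/DMA, 450 nm LEDs, rt, 2–4 h, N2
Reagents that add atoms: none
Why: Proposed new method: a visible-light iridium/nickel dual-catalysed deoxygenative C(sp3)–C(sp2) coupling of an unprotected, chelated, di-ortho-oxygenated iodophenol with a β-stereogenic homoallylic alcohol. The excited iridium photocatalyst oxidises the electron-rich aminal 6, quinuclidine removes its C2–H, and β-scission (driven by formation of the aromatic benzoxazolone) releases the primary lavandulyl radical; this is captured by the aryl–nickel species formed by oxidative addition of zerovalent nickel into the C–I bond of 3, and reductive elimination from trivalent nickel forms the aryl–CH2 bond. The stereocentre is β to the radical carbon and is carried over unchanged from 4 (the aminal carbon of 6 is an uncontrolled, transient centre). The 10 mol% nickel loading is chosen so that radical capture (about 10^4 s^-1) outruns the 1,2-vinyl shift of the homoallyl radical (about 10^3 s^-1 or slower, since 3-exo attack is on a methyl-substituted carbon), and the weakly oxidising photocatalyst cannot turn quinuclidine into a hydrogen-abstracting radical cation that would attack the allylic C–H. The closest known reaction type is the benzoxazolium-mediated metallaphotoredox deoxygenative arylation of alcohols with simple aryl bromides, which has not been shown for free-phenol, 2,6-dioxygenated aryl iodides or for rearrangement-prone homoallylic radicals.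

**Step 4**
Reactants: 7 1-{2-hydroxy-6-methoxy-4-(methoxymethoxy)-3-[(2S)-5-methyl-2-(prop-1-en-2-yl)hex-4-en-1-yl]phenyl}ethan-1-one; 8 2,4-bis(methoxymethoxy)benzaldehyde
Product: 10 (2E)-3-[2,4-bis(methoxymethoxy)phenyl]-1-{2-hydroxy-6-methoxy-4-(methoxymethoxy)-3-[(2S)-5-methyl-2-(prop-1-en-2-yl)hex-4-en-1-yl]phenyl}prop-2-en-1-one, via aldol β-hydroxy ketone 9 (not isolated)
Conditions: 8 (1.3 equiv), KOH (50% aq., 15 equiv), EtOH, rt, 36 h, Ar, dark; then cold 1 M HCl to pH 5
Reagents that add atoms: none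
Why: Claisen–Schmidt (crossed aldol) condensation of the methyl ketone enolate with the non-enolisable aldehyde, followed by E1cB dehydration to the thermodynamically favoured E-enone; the carbinol centre of 9 forms without control and is destroyed on dehydration, while the lavandulyl stereocentre is non-acidic and untouched and MOM ethers are base-stable.

**Step 5**
Reactants: 10 (2E)-3-[2,4-bis(methoxymethoxy)phenyl]-1-{2-hydroxy-6-methoxy-4-(methoxymethoxy)-3-[(2S)-5-methyl-2-(prop-1-en-2-yl)hex-4-en-1-yl]phenyl}prop-2-en-1-one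
Product: 11 (2E)-1-{2,4-dihydroxy-6-methoxy-3-[(2S)-5-methyl-2-(prop-1-en-2-yl)hex-4-en-1-yl]phenyl}-3-(2,4-dihydroxyphenyl)prop-2-en-1-one
Conditions: 3 M aq. HCl/MeOH (1:5), 40 °C, 1–2 h (TLC control), Ar, dark
Reagents that add atoms: none
Why: Acid-catalysed acetal solvolysis (MOM removal) of the three aryl MOM ethers is faster than protonation of the 1,1-disubstituted and trisubstituted alkenes at this acidity and temperature, as in MOM-based syntheses of prenylated 2'-hydroxychalcones; the stereocentre and the E-enone are not affected.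

**Compound list**
1 | 1-(2,4-dihydroxy-6-methoxyphenyl)ethan-1-one | CC(=O)c1c(O)cc(O)cc1OC | starting material
2 | 1-[2-hydroxy-6-methoxy-4-(methoxymethoxy)phenyl]ethan-1-one | CC(=O)c1c(O)cc(OCOC)cc1OC | intermediate
3 | 1-[2-hydroxy-3-iodo-6-methoxy-4-(methoxymethoxy)phenyl]ethan-1-one | CC(=O)c1c(O)c(I)c(OCOC)cc1OC | intermediate
4 | (2R)-5-methyl-2-(prop-1-en-2-yl)hex-4-en-1-ol, (R)-lavandulol | CC(C)=CC[C@@H](CO)C(C)=C | starting material
5 | 5,7-di-tert-butyl-3-phenyl-1,3-benzoxazol-3-ium tetrafluoroborate | CC(C)(C)c1cc(C(C)(C)C)c2oc[n+](-c3ccccc3)c2c1.F[B-](F)(F)F | starting material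
6 | 5,7-di-tert-butyl-2-{[(2R)-5-methyl-2-(prop-1-en-2-yl)hex-4-en-1-yl]oxy}-3-phenyl-2,3-dihydro-1,3-benzoxazole (formed in the flask, both epimers at the aminal carbon) | CC(C)(C)c1cc(C(C)(C)C)c2OC(OC[C@H](CC=C(C)C)C(C)=C)N(c3ccccc3)c2c1 | intermediate
7 | 1-{2-hydroxy-6-methoxy-4-(methoxymethoxy)-3-[(2S)-5-methyl-2-(prop-1-en-2-yl)hex-4-en-1-yl]phenyl}ethan-1-one | CC(=O)c1c(O)c(C[C@H](CC=C(C)C)C(C)=C)c(OCOC)cc1OC | intermediate
8 | 2,4-bis(methoxymethoxy)benzaldehyde | O=Cc1ccc(OCOC)cc1OCOC | starting material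
9 | 3-[2,4-bis(methoxymethoxy)phenyl]-3-hydroxy-1-{2-hydroxy-6-methoxy-4-(methoxymethoxy)-3-[(2S)-5-methyl-2-(prop-1-en-2-yl)hex-4-en-1-yl]phenyl}propan-1-one (formed in the flask, both carbinol epimers) | COCOc1ccc(C(O)CC(=O)c2c(O)c(C[C@H](CC=C(C)C)C(C)=C)c(OCOC)cc2OC)c(OCOC)c1 | intermediate
10 | (2E)-3-[2,4-bis(methoxymethoxy)phenyl]-1-{2-hydroxy-6-methoxy-4-(methoxymethoxy)-3-[(2S)-5-methyl-2-(prop-1-en-2-yl)hex-4-en-1-yl]phenyl}prop-2-en-1-one | COCOc1ccc(/C=C/C(=O)c2c(O)c(C[C@H](CC=C(C)C)C(C)=C)c(OCOC)cc2OC)c(OCOC)c1 | intermediate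
11 | (2E)-1-{2,4-dihydroxy-6-methoxy-3-[(2S)-5-methyl-2-(prop-1-en-2-yl)hex-4-en-1-yl]phenyl}-3-(2,4-dihydroxyphenyl)prop-2-en-1-one (CNP0152102.3) | C=C(C)[C@@H](CC=C(C)C)Cc1c(O)cc(OC)c(C(=O)/C=C/c2ccc(O)cc2O)c1O | target

**Totals**
Total step count: 5. Longest linear sequence: 5 steps (1 → 2 → 3 → 7 → 10 → 11); 4, 5 and 8 enter as bought materials.

**Three steps most likely to fail**

Step 3, the proposed new coupling. The risks are slow radical capture at the di-ortho-substituted aryl–nickel centre, interference by the free phenol, hydrodeiodination of 3, and partial 1,2-vinyl shift of the lavandulyl radical. The fallback uses known two-electron chemistry; it sets out from 4 and 3 and comes back to the route at 7. Alcohol 4 is converted by Appel iodination (I2, PPh3, imidazole, CH2Cl2, 0 °C) into (3R)-3-(iodomethyl)-2,6-dimethylhepta-1,5-diene F1. Zinc insertion (Zn dust activated with 1,2-dibromoethane/TMSCl, LiCl, THF, 35 °C) gives iodo[(2R)-5-methyl-2-(prop-1-en-2-yl)hex-4-en-1-yl]zinc F2. Negishi coupling of F2 (2.5 equiv, slow addition so that coupling outpaces protonation by the chelated phenol) with 3 under Pd(OAc)2 (2 mol%)/SPhos (4 mol%) in THF at rt gives 7. No free radical is generated at the CH2 carbon in the coupling, and the stereocentre is again untouched.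

Step 5, the global MOM removal. The risks are acid-promoted cyclisation of a freed phenol onto the isopropenyl group, hydration of the alkenes, and chalcone-to-flavanone closure. The fallback abandons Brønsted-acid solvolysis for a buffered trans-silylation; it sets out from 10 and comes back at 11. Treatment of 10 with TMSOTf (8 equiv) and 2,2'-bipyridyl (12 equiv) in MeCN at 0 °C → rt converts each aryl MOM ether (and the free phenol) into its silyl ether, giving (2E)-1-{6-methoxy-3-[(2S)-5-methyl-2-(prop-1-en-2-yl)hex-4-en-1-yl]-2,4-bis(trimethylsilyloxy)phenyl}-3-[2,4-bis(trimethylsilyloxy)phenyl]prop-2-en-1-one F6. Neutral hydrolysis of F6 (H2O/THF, rt) gives 11 without any strong protic acid reaching the alkenes.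

Step 4, the Claisen–Schmidt condensation. The risks are sluggish condensation of the phenoxide-deactivated, hindered ketone and partial flavanone formation from the 2'-hydroxychalcone under base. The fallback removes the free phenol before the condensation; it sets out from 7 and comes back at 11. Ketone 7 is alkylated (NaH, MOMCl, DMF, 0 °C → rt) to 1-{6-methoxy-2,4-bis(methoxymethoxy)-3-[(2S)-5-methyl-2-(prop-1-en-2-yl)hex-4-en-1-yl]phenyl}ethan-1-one F3. Condensation of F3 with 8 (KOH, EtOH, rt) passes through 3-[2,4-bis(methoxymethoxy)phenyl]-3-hydroxy-1-{6-methoxy-2,4-bis(methoxymethoxy)-3-[(2S)-5-methyl-2-(prop-1-en-2-yl)hex-4-en-1-yl]phenyl}propan-1-one F4 (formed in the flask) to (2E)-3-[2,4-bis(methoxymethoxy)phenyl]-1-{6-methoxy-2,4-bis(methoxymethoxy)-3-[(2S)-5-methyl-2-(prop-1-en-2-yl)hex-4-en-1-yl]phenyl}prop-2-en-1-one F5, which cannot close to a flavanone. Removal of all four MOM groups from F5 (3 M aq. HCl/MeOH, 40 °C) gives 11.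

**Further compounds**
F1 | step 3 | (3R)-3-(iodomethyl)-2,6-dimethylhepta-1,5-diene | CC(C)=CC[C@@H](CI)C(C)=C
F2 | step 3 | iodo[(2R)-5-methyl-2-(prop-1-en-2-yl)hex-4-en-1-yl]zinc | CC(C)=CC[C@@H](C[Zn]I)C(C)=C
F3 | step 4 | 1-{6-methoxy-2,4-bis(methoxymethoxy)-3-[(2S)-5-methyl-2-(prop-1-en-2-yl)hex-4-en-1-yl]phenyl}ethan-1-one | CC(=O)c1c(OCOC)c(C[C@H](CC=C(C)C)C(C)=C)c(OCOC)cc1OC
F4 | step 4 | 3-[2,4-bis(methoxymethoxy)phenyl]-3-hydroxy-1-{6-methoxy-2,4-bis(methoxymethoxy)-3-[(2S)-5-methyl-2-(prop-1-en-2-yl)hex-4-en-1-yl]phenyl}propan-1-one | COCOc1ccc(C(O)CC(=O)c2c(OCOC)c(C[C@H](CC=C(C)C)C(C)=C)c(OCOC)cc2OC)c(OCOC)c1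
F5 | step 4 | (2E)-3-[2,4-bis(methoxymethoxy)phenyl]-1-{6-methoxy-2,4-bis(methoxymethoxy)-3-[(2S)-5-methyl-2-(prop-1-en-2-yl)hex-4-en-1-yl]phenyl}prop-2-en-1-one | COCOc1ccc(/C=C/C(=O)c2c(OCOC)c(C[C@H](CC=C(C)C)C(C)=C)c(OCOC)cc2OC)c(OCOC)c1
F6 | step 5 | (2E)-1-{6-methoxy-3-[(2S)-5-methyl-2-(prop-1-en-2-yl)hex-4-en-1-yl]-2,4-bis(trimethylsilyloxy)phenyl}-3-[2,4-bis(trimethylsilyloxy)phenyl]prop-2-en-1-one | C=C(C)[C@@H](CC=C(C)C)Cc1c(O[Si](C)(C)C)cc(OC)c(C(=O)/C=C/c2ccc(O[Si](C)(C)C)cc2O[Si](C)(C)C)c1O[Si](C)(C)C
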